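**Retrosynthetic overview**

1. Target ⇒ Mukaiyama hydration of the isopropenyl tricycle ⇒ oxidative radical cascade (two 5-exo closures) of a monocyclic 2-isobutyryl-6-methyl-4,6-diprenyl cyclohexanetrione.
2. That trione ⇒ late union of two halves of 14 non-hydrogen atoms each: the (R)-methyl hydrogen 2-methyl-2-prenylmalonate (as acid chloride) and 2,9-dimethyldec-8-ene-3,5-dione, by diketone-dianion C-acylation and Claisen ring closure.
3. Half-ester ⇒ enzymatic desymmetrisation of dimethyl 2-methyl-2-prenylmalonate ⇒ methylmalonic acid and prenyl bromide.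
4. Diketone ⇒ aldol addition and oxidation of 3-methylbutan-2-one with 5-methylhex-4-enal ⇒ Claisen rearrangement from 2-methylbut-3-en-2-ol and ethyl vinyl ether.
5. Ring order: six-membered triketone ring (ring C) first, then in one cascade the bridging cyclopentanone (ring B, giving the bicyclo[3.2.1]octane) and last the gem-dimethylcyclopentane (ring A); the malonate quaternary carbon is the only preset stereocentre.

Assumption: pig liver esterase is taken to hydrolyse the pro-S ester group of dimethyl 2-methyl-2-prenylmalonate; the sense and level of this selectivity must be confirmed on the first run.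

**Route**

Step 1
Reactants: 1 methylmalonic acid (2-methylpropanedioic acid)
Product: 2 dimethyl 2-methylpropanedioate
Conditions: MeOH (solvent), H2SO4 (cat.), reflux
Reagents that add atoms: methanol (SMILES: CO)
Why: Fischer esterification driven by excess methanol gives the diester needed for enolate alkylation, and no stereocentre is formed.

Step 2
Reactants: 2 dimethyl 2-methylpropanedioate; 3 1-bromo-3-methylbut-2-ene (prenyl bromide)
Product: 4 dimethyl 2-methyl-2-(3-methylbut-2-en-1-yl)propanedioate
Conditions: NaH (1.1 equiv), THF, 0 °C; then 3, 0 → 23 °C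
Reagents that add atoms: none
Why: Malonic ester alkylation (SN2 of the sodium enolate on the primary allylic bromide) builds the quaternary carbon, which is still prochiral because its two ester groups are identical.

Step 3
Reactants: 4 dimethyl 2-methyl-2-(3-methylbut-2-en-1-yl)propanedioate
Product: 5 (2R)-2-(methoxycarbonyl)-2,5-dimethylhex-4-enoic acid
Conditions: pig liver esterase, 0.1 M phosphate buffer pH 7.5/DMSO 4:1, 25 °C, pH held at 7.5 with 1 M NaOH; then 2 M HCl to pH 2
Reagents that add atoms: water (SMILES: O)
Why: Enzymatic desymmetrisation (enantiotopic-group-selective ester hydrolysis) cleaves only the pro-S methoxycarbonyl group and stops at the monocarboxylate, so the quaternary carbon becomes the R stereocentre.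

Step 4
Reactants: 6 2-methylbut-3-en-2-ol; 7 ethyl vinyl ether
Product: 10 5-methylhex-4-enal, via mixed acetal 8 (not isolated), via allyl vinyl ether 9 (not isolated)
Conditions: 7 (3 equiv), H3PO4 (cat.), 150 °C, sealed vessel
Reagents that add atoms: none
Why: Acid-catalysed vinyl transfer gives the tertiary allyl vinyl ether, whose Claisen [3,3]-sigmatropic rearrangement (Saucy–Marbet type) delivers the γ,δ-unsaturated aldehyde with the trisubstituted alkene, and no stereocentre is formed.

Step 5
Reactants: 10 5-methylhex-4-enal; 11 3-methylbutan-2-one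
Product: 12 5-hydroxy-2,9-dimethyldec-8-en-3-one (racemic)
Conditions: 11, LiN(i-Pr)2 (1.05 equiv), THF, −78 °C; then 10; AcOH quench
Reagents that add atoms: none
Why: Directed aldol addition, in which kinetic deprotonation at the methyl group gives the less substituted lithium enolate that adds to the aldehyde; the new carbinol centre is racemic and is erased in step 6.

Step 6
Reactants: 12 5-hydroxy-2,9-dimethyldec-8-en-3-one
Product: 13 2,9-dimethyldec-8-ene-3,5-dione
Conditions: 2-iodoxybenzoic acid (IBX, 2 equiv), EtOAc, 77 °C
Reagents that add atoms: none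
Why: IBX oxidation converts the β-hydroxy ketone into the β-diketone cleanly and leaves the trisubstituted alkene untouched.

Step 7
Reactants: 5 (2R)-2-(methoxycarbonyl)-2,5-dimethylhex-4-enoic acid; 13 2,9-dimethyldec-8-ene-3,5-dione
Product: 16 (6R)-3,5-dihydroxy-6-methyl-4,6-bis(3-methylbut-2-en-1-yl)-2-(2-methylpropanoyl)cyclohexa-2,4-dien-1-one, via acid chloride 14 (not isolated), via triketo ester 15 (not isolated)
Conditions: 5, Ghosez reagent (1-chloro-N,N,2-trimethylprop-1-en-1-amine), CH2Cl2, 0 → 23 °C, solvent changed to THF; added to 13 (2.0 equiv, excess recovered) + LiN(i-Pr)2 (4.1 equiv), THF, −78 → 0 °C; then NaOMe (3 equiv), MeOH, 23 → 50 °C; 1 M HCl work-up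
Reagents that add atoms: none
Why: Claisen-type C-acylation of the 1,3-diketone dianion at its terminal CH2 (C-6) by the acid chloride gives the 3,5,7-triketo ester, whose central diketone carbon then attacks the methyl ester in an intramolecular Claisen (Dieckmann-type) condensation to close the six-membered ring as its stabilised enolate; the quaternary stereocentre has no α-hydrogen and is carried through unchanged (acid-chloride carbon becomes C-5 and ester carbon C-1, hence 6R).

Step 8
Reactants: 16 (6R)-3,5-dihydroxy-6-methyl-4,6-bis(3-methylbut-2-en-1-yl)-2-(2-methylpropanoyl)cyclohexa-2,4-dien-1-one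
Product: 17 (1S,3S,5S,7S)-8-hydroxy-4,4,7-trimethyl-9-(2-methylpropanoyl)-3-(prop-1-en-2-yl)tricyclo[5.3.1.0^1,5]undec-8-ene-10,11-dione
Conditions: Mn(OAc)3·2H2O (2.2 equiv), Cu(OAc)2·H2O (0.2 equiv), AcOH, 23 °C; preparative HPLC
Reagents that add atoms: none
Why: Mn(OAc)3-mediated oxidative radical cyclisation cascade, in which the radical at C-4 of the enolised triketone adds 5-exo to the prenyl group on C-6, the resulting tertiary radical adds 5-exo to the C-4 prenyl group and Cu(OAc)2 oxidises the last radical to the isopropenyl group; bridging from the fixed quaternary carbon sets C-1, only the exo radical can close the last ring so C-5 follows, and a chair-like transition state places the side chain on the convex face at C-3, the co-formed C-3 epimer being removed by HPLC.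

Step 9
Reactants: 17 (1S,3S,5S,7S)-8-hydroxy-4,4,7-trimethyl-9-(2-methylpropanoyl)-3-(prop-1-en-2-yl)tricyclo[5.3.1.0^1,5]undec-8-ene-10,11-dione
Product: 18 (1S,3R,5S,7S)-8-hydroxy-3-(2-hydroxypropan-2-yl)-4,4,7-trimethyl-9-(2-methylpropanoyl)tricyclo[5.3.1.0^1,5]undec-8-ene-10,11-dione
Conditions: Co(acac)2 (20 mol%), PhSiH3 (2.5 equiv), O2 (1 atm), THF, 23 °C
Reagents that add atoms: dioxygen (SMILES: O=O)
Why: Mukaiyama hydration, in which a cobalt hydride transfers a hydrogen atom to the CH2 end of the 1,1-disubstituted alkene, O2 traps the tertiary radical and the silane reduces the peroxide, gives the Markovnikov tertiary alcohol without a carbocation, so no stereocentre is touched and no ether forms with the neighbouring enol (the C-3 descriptor changes from S to R only through substituent priorities).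

**Compound list**

1 | methylmalonic acid (2-methylpropanedioic acid) | CC(C(=O)O)C(=O)O | starting material
2 | dimethyl 2-methylpropanedioate | COC(=O)C(C)C(=O)OC | intermediate
3 | 1-bromo-3-methylbut-2-ene (prenyl bromide) | CC(C)=CCBr | starting material
4 | dimethyl 2-methyl-2-(3-methylbut-2-en-1-yl)propanedioate | COC(=O)C(C)(CC=C(C)C)C(=O)OC | intermediate
5 | (2R)-2-(methoxycarbonyl)-2,5-dimethylhex-4-enoic acid | COC(=O)[C@](C(=O)O)(C)CC=C(C)C | intermediate
6 | 2-methylbut-3-en-2-ol | CC(C)(O)C=C | starting material
7 | ethyl vinyl ether (ethoxyethene) | CCOC=C | starting material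
8 | 3-(1-ethoxyethoxy)-3-methylbut-1-ene (racemic mixed acetal) | CCOC(C)OC(C)(C)C=C | intermediate
9 | 3-(ethenyloxy)-3-methylbut-1-ene | C=COC(C)(C)C=C | intermediate
10 | 5-methylhex-4-enal | CC(C)=CCCC=O | intermediate
11 | 3-methylbutan-2-one | CC(C)C(C)=O | starting material
12 | 5-hydroxy-2,9-dimethyldec-8-en-3-one (racemic) | CC(C)C(=O)CC(O)CCC=C(C)C | intermediate
13 | 2,9-dimethyldec-8-ene-3,5-dione | CC(C)C(=O)CC(=O)CCC=C(C)C | intermediate
14 | methyl (2S)-2-(chlorocarbonyl)-2,5-dimethylhex-4-enoate | COC(=O)[C@](C(=O)Cl)(C)CC=C(C)C | intermediate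
15 | methyl (2R)-2,8-dimethyl-2,4-bis(3-methylbut-2-en-1-yl)-3,5,7-trioxononanoate (C-4 epimers, enolised) | COC(=O)[C@](C(=O)C(CC=C(C)C)C(=O)CC(=O)C(C)C)(C)CC=C(C)C | intermediate
16 | (6R)-3,5-dihydroxy-6-methyl-4,6-bis(3-methylbut-2-en-1-yl)-2-(2-methylpropanoyl)cyclohexa-2,4-dien-1-one | CC(C)C(=O)C1=C(O)C(CC=C(C)C)=C(O)[C@@](C)(CC=C(C)C)C1=O | intermediate
17 | (1S,3S,5S,7S)-8-hydroxy-4,4,7-trimethyl-9-(2-methylpropanoyl)-3-(prop-1-en-2-yl)tricyclo[5.3.1.0^1,5]undec-8-ene-10,11-dione | CC(C)C(=O)C1=C(O)[C@]2(C)C[C@H]3C(C)(C)[C@H](C(C)=C)C[C@@]3(C1=O)C2=O | intermediate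
18 | (1S,3R,5S,7S)-8-hydroxy-3-(2-hydroxypropan-2-yl)-4,4,7-trimethyl-9-(2-methylpropanoyl)tricyclo[5.3.1.0^1,5]undec-8-ene-10,11-dione | CC(C)C(=O)C1=C(O)[C@]2(C)C[C@H]3C(C)(C)[C@H](C(C)(C)O)C[C@@]3(C1=O)C2=O | target

**Totals**

Total step count: 9.
Longest linear sequence: 6 steps (steps 1, 2, 3, 7, 8, 9; the branch through steps 4, 5, 6 is equally long).

**Steps most likely to fail**

Step 3. The enantiomeric excess of the esterase hydrolysis of a methyl/prenyl malonate may be only moderate, and its sense is assumed. The fallback sets out from 4 and comes back at 5. Desymmetrising hydrosilylation of 4 with HSiMe(OEt)2 under a dinuclear zinc catalyst made from ZnEt2 and a chiral pipecolinol-derived tetradentate aminophenol ligand (the ligand enantiomer that reduces the pro-S ester), followed by NH4F in MeOH, gives methyl (2R)-2-(hydroxymethyl)-2,5-dimethylhex-4-enoate F1. Oxidation of this neopentyl alcohol with TEMPO and PhI(OAc)2 in MeCN–water then gives acid 5.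

Step 7. The acid chloride may O-acylate or doubly acylate the dianion, and the triketo ester may close through oxygen to a pyranone or suffer retro-Claisen cleavage under methoxide. The fallback sets out from 14 (made from 5 as in step 7) together with 13 and comes back at 16. Reduction of 14 with LiAlH(Ot-Bu)3 in THF at −78 °C gives methyl (2R)-2-formyl-2,5-dimethylhex-4-enoate F2. Aldol addition of the dilithio dianion of 13 (2 equiv LiN(i-Pr)2) through its C-6 to this non-enolisable aldehyde gives methyl (2R)-3-hydroxy-2,8-dimethyl-2,4-bis(3-methylbut-2-en-1-yl)-5,7-dioxononanoate F3 as a diastereomer mixture. IBX oxidation gives triketo ester 15, now isolated, and NaOMe in MeOH closes it to 16.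

Step 8. The cascade is expected to give a moderate yield and both C-3 epimers, and their HPLC separation may be poor. The fallback sets out from 16 and comes back at 18, passing by 17 and step 9. With Mn(OAc)3·2H2O alone (no copper salt) in AcOH the final tertiary radical is oxidised to the cation. In the required C-3 series this cation lies cis to the C-10 enol oxygen and is captured as the cyclic enol ether F4, which the other epimer cannot form and which is separated by flash chromatography. Aqueous LiOH in THF then opens this vinylogous ester by addition–elimination at C-10 and releases the tertiary alcohol 18.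

**Further compounds**

F1 | step 3 | methyl (2R)-2-(hydroxymethyl)-2,5-dimethylhex-4-enoate | COC(=O)[C@](CO)(C)CC=C(C)C
F2 | step 7 | methyl (2R)-2-formyl-2,5-dimethylhex-4-enoate | COC(=O)[C@](C=O)(C)CC=C(C)C
F3 | step 7 | methyl (2R)-3-hydroxy-2,8-dimethyl-2,4-bis(3-methylbut-2-en-1-yl)-5,7-dioxononanoate (C-3/C-4 diastereomer mixture) | COC(=O)[C@](C(O)C(CC=C(C)C)C(=O)CC(=O)C(C)C)(C)CC=C(C)C
F4 | step 8 | cyclic enol ether of 18 (oxygen on C-10 bonded to the side-chain carbinol carbon, C-9=C-10 double bond, ketones at C-8 and C-11, stereocentres as in 18) | CC(C)C(=O)C1=C2OC(C)(C)[C@@H]3C[C@]24C(=O)[C@](C)(C1=O)C[C@H]4C3(C)C
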